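**Strategy.** Benzofuran numbering is used (O1, C2, C3, C3a, C4–C7, C7a). The target is an O-alkyl vinylogous ester, O1–C7a=C7–C6=O, with the quaternary, allyl-bearing C3a next to C7a. The dihydrofuran ring is therefore closed by making the O1–C7a and C3–C3a bonds together, in a Lewis-acid formal [3+2] cyclisation of a cis aryl epoxide (O1, C2, C3) with an achiral cyclic 1-methoxy-3-silyloxy diene whose nucleophilic terminus is C3a. The diene comes from a transposed vinylogous ester (carbonyl at C7a, methyl enol ether at C6); acid in the same flask closes the ring and moves the carbonyl to C6. The C5 methoxy group is added last.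

Key step: step 7

Remark on the chemistry: compounds 1 and 6 are taken as commercial. The C5 configuration (methoxy trans to the pseudo-axial allyl group, α to the C6 ketone) is assumed to be the more stable one, so kinetic and equilibrium control should point the same way.

**Step 1**
Reactants: 1 2-methoxyresorcinol (2-methoxybenzene-1,3-diol)
Product: 2 2-methoxycyclohexane-1,3-dione
Conditions: H2 (5 bar), 5% Pd/C, NaOH (1.1 equiv), H2O, 50 °C; then HCl to pH 2
Reagents that add atoms: none
Why: Partial hydrogenation of the resorcinol monoanion (resorcinol-to-dihydroresorcinol reduction) should stop at the dione enolate, which resists further reduction; no stereocentre.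

**Step 2**
Reactants: 2 2-methoxycyclohexane-1,3-dione
Product: 3 2,3-dimethoxycyclohex-2-en-1-one
Conditions: HC(OMe)3, MeOH, p-TsOH (cat.), 60 °C
Reagents that add atoms: trimethyl orthoformate, COC(OC)OC
Why: Acid-catalysed O-methylation of the enol of a symmetric cyclic 1,3-dione (vinylogous ester formation) can give only one product.

**Step 3**
Reactants: 3 2,3-dimethoxycyclohex-2-en-1-one
Product: 4 (±)-6-allyl-2,3-dimethoxycyclohex-2-en-1-one
Conditions: LiN(iPr)2, THF, −78 °C; allyl bromide, −78 to 0 °C
Reagents that add atoms: allyl bromide, C=CCBr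
Why: Stork–Danheiser kinetic α'-alkylation of a vinylogous ester; the C6 stereocentre is racemic and is erased in step 4.

**Step 4**
Reactants: 4 (±)-6-allyl-2,3-dimethoxycyclohex-2-en-1-one
Product: 5 [(2-allyl-5,6-dimethoxycyclohexa-1,5-dien-1-yl)oxy]trimethylsilane
Conditions: LiN(iPr)2, THF, −78 °C; Me3SiCl, −78 to 0 °C; non-aqueous work-up (pentane, filtration), used crude
Reagents that add atoms: chlorotrimethylsilane, C[Si](C)(C)Cl
Why: A second kinetic α'-deprotonation (as in α',α'-dialkylation of vinylogous esters) and O-silylation should give the achiral cross-conjugated silyl dienol ether whose terminus is the allyl-bearing carbon.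

**Step 5**
Reactants: 6 3,4,5-trimethoxybenzaldehyde
Product: 7 (Z)-1,2,3-trimethoxy-5-(prop-1-en-1-yl)benzene
Conditions: EtPPh3Br, NaN(SiMe3)2, THF, −78 to 23 °C; minor E isomer removed by chromatography
Reagents that add atoms: ethyltriphenylphosphonium bromide, CC[P+](c1ccccc1)(c1ccccc1)c1ccccc1.[Br-]
Why: Salt-free Wittig olefination with a non-stabilised ylide should give the Z alkene under kinetic control; the cis geometry is needed so that inversion at the benzylic carbon in step 7 leads to the trans 2,3-relationship.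

**Step 6**
Reactants: 7 (Z)-1,2,3-trimethoxy-5-(prop-1-en-1-yl)benzene
Product: 8 (2R,3S)-2-methyl-3-(3,4,5-trimethoxyphenyl)oxirane (cis)
Conditions: (S,S)-[N,N'-bis(3,5-di-tert-butylsalicylidene)cyclohexane-1,2-diaminato]MnCl (trivalent manganese, 4 mol %), NaOCl (aq., pH 11.3), 4-phenylpyridine N-oxide, CH2Cl2, 0 °C
Reagents that add atoms: sodium hypochlorite, [Na+].[O-]Cl
Why: Jacobsen–Katsuki epoxidation is best suited to cis-disubstituted aryl alkenes; the (S,S)-catalyst should deliver oxygen to the face that gives the (2R,3S)-cis-epoxide (the sense known for cis-β-methylstyrene), setting both stereocentres.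

**Step 7**
Reactants: 5 [(2-allyl-5,6-dimethoxycyclohexa-1,5-dien-1-yl)oxy]trimethylsilane; 8 (2R,3S)-2-methyl-3-(3,4,5-trimethoxyphenyl)oxirane
Product: 11 (2R,3S,3aR)-3a-allyl-7-methoxy-2-methyl-3-(3,4,5-trimethoxyphenyl)-3,3a,4,5-tetrahydro-1-benzofuran-6(2H)-one, via hydroxy ketone 9 (not isolated), via cyclic hemiketal 10 (not isolated)
Conditions: TiCl4 (1.1 equiv), 4 Å molecular sieves, CH2Cl2, −78 to −30 °C; then 1 M HCl, THF, 23 °C, same flask
Reagents that add atoms: water, O
Why: TiCl4 activates the epoxide, whose benzylic carbon C3 is attacked with inversion by the terminal carbon C3a of the 1-methoxy-3-silyloxy diene (Mukaiyama-type epoxide opening, the first half of the known Lewis-acid [3+2] cyclisation of 1,3-dioxygenated silyl dienol ethers with epoxides to 2-alkylidene tetrahydrofurans), giving hydroxy ketone 9. In acid the C2 hydroxyl adds to the C7a ketone (5-exo-trig, hemiketal 10), water is lost to an alkoxy-allyl cation, and hydrolysis at C6 with loss of methanol transposes the carbonyl from C7a to C6 while the O1–C7a enol-ether bond stays (a Stork–Danheiser-type 1,3-transposition with an internal oxygen nucleophile). C2 is carried unchanged from the epoxide, and C3 is set by inversion at the benzylic carbon of the cis-epoxide, which places methyl and aryl trans on the new ring. C3a is set in the C–C bond formation by an exo approach in which the aryl group points away from the carbocycle and the small hydrogen lies over it, which places aryl cis to allyl. The step needs benzylic regioselectivity in the epoxide, secured by the trimethoxyphenyl group, and attack through C3a rather than C7, secured because C3a is the terminus of the donor-substituted diene and gives the fully delocalised silyloxy/methoxy allyl cation. The diene is achiral, so the epoxide is the only source of absolute configuration.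

**Step 8**
Reactants: 11 (2R,3S,3aR)-3a-allyl-7-methoxy-2-methyl-3-(3,4,5-trimethoxyphenyl)-3,3a,4,5-tetrahydro-1-benzofuran-6(2H)-one
Product: 12 (2R,3S,3aS,5S)-3a-allyl-5-hydroxy-7-methoxy-2-methyl-3-(3,4,5-trimethoxyphenyl)-3,3a,4,5-tetrahydro-1-benzofuran-6(2H)-one
Conditions: KN(SiMe3)2, THF, −78 °C; 2-(phenylsulfonyl)-3-phenyloxaziridine, −78 °C; AcOH quench
Reagents that add atoms: 2-(phenylsulfonyl)-3-phenyloxaziridine, O=S(=O)(c1ccccc1)N1OC1c1ccccc1
Why: C5 is the only enolisable position (C3a is quaternary), and oxaziridine oxidation of the α'-enolate (Davis-type hydroxylation) should occur anti to the pseudo-axial allyl group, giving hydroxyl trans to allyl.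

**Step 9**
Reactants: 12 (2R,3S,3aS,5S)-3a-allyl-5-hydroxy-7-methoxy-2-methyl-3-(3,4,5-trimethoxyphenyl)-3,3a,4,5-tetrahydro-1-benzofuran-6(2H)-one
Product: 13 (2R,3S,3aS,5S)-3a-allyl-5,7-dimethoxy-2-methyl-3-(3,4,5-trimethoxyphenyl)-3,3a,4,5-tetrahydro-1-benzofuran-6(2H)-one (CNP0136253.1)
Conditions: MeI (excess), Ag2O, 4 Å molecular sieves, CH2Cl2, 23 °C, dark
Reagents that add atoms: iodomethane, CI
Why: Purdie-type O-methylation of the α-ketol under near-neutral conditions forms no new stereocentre and should keep the C5 configuration.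

**Compound list**
1 | 2-methoxyresorcinol | COc1c(O)cccc1O | starting material
2 | 2-methoxycyclohexane-1,3-dione | COC1C(=O)CCCC1=O | intermediate
3 | 2,3-dimethoxycyclohex-2-en-1-one | COC1=C(OC)C(=O)CCC1 | intermediate
4 | (±)-6-allyl-2,3-dimethoxycyclohex-2-en-1-one | C=CCC1CCC(OC)=C(OC)C1=O | intermediate
5 | [(2-allyl-5,6-dimethoxycyclohexa-1,5-dien-1-yl)oxy]trimethylsilane | C=CCC1=C(O[Si](C)(C)C)C(OC)=C(OC)CC1 | intermediate
6 | 3,4,5-trimethoxybenzaldehyde | COc1cc(C=O)cc(OC)c1OC | starting material
7 | (Z)-1,2,3-trimethoxy-5-(prop-1-en-1-yl)benzene | C/C=C\c1cc(OC)c(OC)c(OC)c1 | intermediate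
8 | (2R,3S)-2-methyl-3-(3,4,5-trimethoxyphenyl)oxirane | C[C@H]1O[C@H]1c1cc(OC)c(OC)c(OC)c1 | intermediate
9 | (6R)-6-allyl-6-[(1S,2R)-2-hydroxy-1-(3,4,5-trimethoxyphenyl)propyl]-2,3-dimethoxycyclohex-2-en-1-one | C=CC[C@]1(CCC(OC)=C(OC)C1=O)[C@H](c1cc(OC)c(OC)c(OC)c1)[C@@H](C)O | intermediate (not isolated)
10 | (2R,3S,3aR)-3a-allyl-6,7-dimethoxy-2-methyl-3-(3,4,5-trimethoxyphenyl)-2,3,3a,4,5,7a-hexahydro-1-benzofuran-7a-ol (7a epimers) | C=CC[C@@]12CCC(OC)=C(OC)C1(O)O[C@H](C)[C@H]2c1cc(OC)c(OC)c(OC)c1 | intermediate (not isolated)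
11 | (2R,3S,3aR)-3a-allyl-7-methoxy-2-methyl-3-(3,4,5-trimethoxyphenyl)-3,3a,4,5-tetrahydro-1-benzofuran-6(2H)-one | C=CC[C@@]12CCC(=O)C(OC)=C1O[C@H](C)[C@H]2c1cc(OC)c(OC)c(OC)c1 | intermediate
12 | (2R,3S,3aS,5S)-3a-allyl-5-hydroxy-7-methoxy-2-methyl-3-(3,4,5-trimethoxyphenyl)-3,3a,4,5-tetrahydro-1-benzofuran-6(2H)-one | C=CC[C@@]12C[C@H](O)C(=O)C(OC)=C1O[C@H](C)[C@H]2c1cc(OC)c(OC)c(OC)c1 | intermediate
13 | (2R,3S,3aS,5S)-3a-allyl-5,7-dimethoxy-2-methyl-3-(3,4,5-trimethoxyphenyl)-3,3a,4,5-tetrahydro-1-benzofuran-6(2H)-one | C=CC[C@@]12C[C@H](OC)C(=O)C(OC)=C1O[C@H](C)[C@H]2c1cc(OC)c(OC)c(OC)c1 | target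

**Total step count:** 9. **Longest linear sequence:** 7 (steps 1–4, 7–9).

**Steps most likely to fail**

1. Step 7. Capture of the opened epoxide by the crowded, tetrasubstituted diene terminus may be slower than hydride shift in the benzylic cation (isomerisation to the aryl acetone) or chloride capture. A free cation would also erode the inversion at C3 and the exo preference at C3a.

2. Step 6. Collapse of the radical intermediate on manganese before ring closure would leak trans-epoxide, and the electron-rich epoxide may open on the catalyst or during isolation. Fallback, setting out from 7 and coming back at 8: 7 is isomerised (I2 cat., light) to (E)-1,2,3-trimethoxy-5-(prop-1-en-1-yl)benzene F1. Shi epoxidation (D-fructose-derived ketone, KHSO5, K2CO3 buffer) should give (2R,3R)-2-methyl-3-(3,4,5-trimethoxyphenyl)oxirane F2 by concerted oxygen transfer. Acid-catalysed hydration (HClO4 cat., H2O/THF) inverts the benzylic carbon to the erythro diol (1S,2R)-1-(3,4,5-trimethoxyphenyl)propane-1,2-diol F3. The one-pot Kolb–Sharpless sequence (MeC(OMe)3, PPTS; AcBr; K2CO3, MeOH) passes through (1R,2R)-1-bromo-1-(3,4,5-trimethoxyphenyl)propan-2-yl acetate F4 and closes the epoxide with net retention at both carbons, giving cis-epoxide 8.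

3. Step 9. Methylation of the hindered secondary α-ketol may be slow, and long exposure risks enolisation with loss of the C5 configuration or α-ketol side reactions. Fallback, setting out from 11 and coming back at 13 without passing through 12: 11 is converted (LiN(iPr)2, Me3SiCl) into its silyl enol ether (2R,3S,3aS)-3a-allyl-7-methoxy-2-methyl-3-(3,4,5-trimethoxyphenyl)-6-(trimethylsilyloxy)-2,3,3a,4-tetrahydro-1-benzofuran F5. Oxidation with iodosylbenzene (trivalent iodine) and BF3·OEt2 in methanol (hypervalent-iodine α-methoxylation of a silyl enol ether) should introduce the C5 methoxy group directly. Brief equilibration with catalytic DBU would then settle C5 in the configuration trans to allyl, giving 13.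

**Further compounds**
F1 | step 6 | (E)-1,2,3-trimethoxy-5-(prop-1-en-1-yl)benzene | C/C=C/c1cc(OC)c(OC)c(OC)c1
F2 | step 6 | (2R,3R)-2-methyl-3-(3,4,5-trimethoxyphenyl)oxirane | C[C@H]1O[C@@H]1c1cc(OC)c(OC)c(OC)c1
F3 | step 6 | (1S,2R)-1-(3,4,5-trimethoxyphenyl)propane-1,2-diol | C[C@@H](O)[C@@H](O)c1cc(OC)c(OC)c(OC)c1
F4 | step 6 | (1R,2R)-1-bromo-1-(3,4,5-trimethoxyphenyl)propan-2-yl acetate | C[C@@H](OC(C)=O)[C@H](Br)c1cc(OC)c(OC)c(OC)c1
F5 | step 9 | (2R,3S,3aS)-3a-allyl-7-methoxy-2-methyl-3-(3,4,5-trimethoxyphenyl)-6-(trimethylsilyloxy)-2,3,3a,4-tetrahydro-1-benzofuran | C=CC[C@@]12CC=C(O[Si](C)(C)C)C(OC)=C1O[C@H](C)[C@H]2c1cc(OC)c(OC)c(OC)c1
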